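## The problem

Compound 28 consists of two oxygen heterocycles that share one arene. A 2,3-trans-3,4-cis tetrahydrofuran (THF: C2 3-hydroxy-4-methoxyphenyl, C3 CH2OH, C4 benzyl) uses as its benzyl arene ring B of a trans-2-aryl-3-hydroxymethyl-2,3-dihydrobenzofuran (DHB). Ring B is therefore 1,2,3,5-tetrasubstituted, with C3a between C4–OMe and C7a–O1 and the CH2 link at C6. The five stereocentres form two clusters (THF C2/C3/C4 and DHB C2/C3) separated by a CH2–arene spacer. Inside a cluster one centre can set its neighbours (THF C4 → C3 → C2, DHB C2 → C3), but nothing is relayed across the spacer, so each cluster needs its own source of absolute configuration. Both C2 atoms are electron-rich benzylic ether carbons: they ionise with acid, can be hydrogenolysed, and the DHB one becomes a quinone-methide precursor once its para phenol is free. Ring B, a resorcinol diether, is a strong carbon nucleophile towards any benzylic cation formed nearby. The enabling feature is that C3a is the only ring-B carbon flanked by two oxygens, so cooperative directed metalation reaches it selectively; and because DHB C3 is bonded to C3a and carries exactly one exocyclic carbon, a vinyl group on the O-bearing benzylic carbon C2 places its internal carbon in 5-exo reach of a radical at C3a and leaves the new radical on the carbon that must become CH2OH.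

## Retrosynthesis

**Unmasking (28 ⇐ 27 ⇐ 26 ⇐ 25).** No skeletal bond is cut. The phenols are carried as benzyl ethers, the THF hydroxymethyl as a silyl ether and the DHB hydroxymethyl as a CH2–B bond in 25. Boron is preferred to oxygen at this carbon because a carbon radical can be made to end on it. The forward steps must oxidise C–B, remove silicon while the phenols are still masked, and cleave two aryl benzyl ethers without touching two cyclic benzylic ethers.

**C3a–C3 (25 ⇒ 23).** Cutting the bond between ring B and C3, together with C–B, leads to the ortho-iodoaryl 1-arylallyl ether 23. The neighbouring cuts are weaker here. O1–C2 closed last would need substitution at an ionisable benzylic carbon; C2–C3 is the carbene route of Alternative 1; a Heck closure of 23 would lose C3–H by β-hydride elimination and end as a benzofuran. A σ-aryl radical is indifferent to the two flanking oxygens, and the primary radical it leaves can be trapped by boron. One ring, one C–C bond and one stereocentre disappear. The forward step must cyclise faster than it borylates the aryl radical, close trans, and leave the allylic ether intact.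

**O1–C2 (23 ⇒ 17 + 21).** The aryl–O–CH bond is cut to iodophenol 17 and the linear cinnamyl carbonate 21. Iridium-catalysed allylic etherification gives the branched ether from an achiral carbonate under catalyst control, which is needed because the THF centres are too remote to help. Mitsunobu or SN1 etherification at this electron-rich benzylic/allylic carbon would leak configuration. The molecule falls into two halves of similar size. The reaction must accept a hindered ortho-iodo aryloxide and give a product that does not re-ionise.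

**C3a–I and phenol release (17 ⇐ 16 ⇐ 14).** The iodine goes in by directed ortho-metalation of carbamate 14; electrophilic iodination would choose the positions next to the CH2 group instead. A diethylcarbamate rather than an acetal-type ether is the phenol mask because it is the stronger director, it tempers ring B in the cationic step below, and it is removed reductively without acid.

**THF ring (14 ⇐ 13 ⇐ 12 ⇐ 11 ⇐ 8 + 9).** O1–C2 of the THF is cut to triol 12 (benzylic cation, 5-exo capture) and C2–C3 to an aldol between lactone 8 and aldehyde 9. The trans lactone becomes the 3,4-cis THF once the ring is switched, and the uncontrolled carbinol centre converges in the SN1 closure. Three contiguous centres are thus reduced to the single centre of 8.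

**CH2–ring B bond and the chiral pool (8 ⇐ 7 ⇐ 5 + 3; 3 ⇐ 1 + 2; 5 ⇐ 4).** The benzylic C–C bond is made by copper-catalysed opening of cyclopropane lactone 3 with the Grignard reagent of bromide 5. This uses the purchased bromide 4 directly and draws the THF configuration from (S)-epichlorohydrin 1 and diethyl malonate 2.

**Carbonate (21 ⇐ 20 ⇐ 19 ⇐ 18).** Routine two-carbon homologation of aldehyde 18, reduction and carbonate formation.

## Roads not taken

**Alternative 1:** The cut is C2–C3 of the DHB. Rh2(PTTL)4 of the appropriate handedness for the (2S) product converts aryldiazoacetate A1 into a rhodium carbene that inserts into the benzylic O–CH2 bond and closes the ring as the cis ester; DBU in the same pot epimerises C3 to the trans ester A2.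
- Merits: both DHB centres come from a catalyst and not from relay, the C3 substituent is one reduction from CH2OH, and no photochemistry is needed.
- Weak points here: the carbene carbon sits on C3a between two ortho oxygens, so the OMe group offers a competing C–H insertion and the aryl carbene is twisted. The p-alkoxybenzyl C–H invites hydride transfer in place of concerted insertion. DBU on a β-aryloxy ester can open the ring by phenoxide elimination. A2 must still be joined to the THF half by an sp3–sp2 coupling at its bromide after the sensitive DHB exists, and A1 needs the same between-the-oxygens functionalisation as the chosen plan.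
- Comparison: this road is better in absolute control at C3 and probably in diastereomeric purity. The chosen plan sets against it a bond formation indifferent to crowding at C3a, a two-step precursor synthesis from a phenol that already carries the THF half, and no late fragment coupling.

**Alternative 2:** The cut removes ring B itself (C3a–C7a and C4–C5). Heating cyclobutenone A3 with siloxyalkyne A4 starts the Danheiser benzannulation cascade (4π opening to a vinylketene, [2+2] with the ynol ether, 4π opening, 6π closure, tautomerisation). It gives resorcinol mono-silyl ether A5 with the future O1 as free OH and the future OMe oxygen as its TIPS ether.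
- Merits: the substitution pattern of ring B is unambiguous, the two oxygens are differentiated from the start, the halves are joined convergently, and the DHB centres are set in an open chain by aldol chemistry.
- Weak points here: A4 is a chiral, doubly silylated ynol ether that needs a long sequence, and A3 needs a ketene cycloaddition on a THF-bearing alkyne. The annulation runs hot with a benzylic silyl ether that can eliminate. Afterwards O1–C2 must still be closed at an electron-rich benzylic carbon, followed by desilylation and O-methylation.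
- Comparison: this road is more convergent and has no regiochemical question on ring B, but it is many steps longer. The chosen plan answers the regiochemistry with one directed lithiation on a purchased arene and makes O1–C2 under catalyst control.

**Alternative 3:** The cut takes C3a–C3 and O1–C2 together. Mn(OAc)3 oxidises dione A6 to its α-radical, which adds to the alkene carbon next to the carbonyl of acylsultam A7; the benzylic radical is oxidised to the cation and captured by the enol oxygen to give A8.
- Merits: two bonds and the ring form in one step from cheap reagents, no halogen is needed, the symmetric dione has no regiochemical issue, and the closure is trans.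
- Weak points here: ring B must afterwards be aromatised without dehydrogenating the dihydrofuran to a benzofuran, which would erase both new centres, and then O-methylated. Trivalent manganese in hot acetic acid meets two benzyl ethers and an ionisable 2-aryl-THF. Facial control by the sultam is modest, and the C6 epimers double every mixture until aromatisation.
- Comparison: for a racemic model this would be the shortest way to the bicyclic core, and it needs neither light nor boron. For the single enantiomer the chosen plan keeps ring B aromatic throughout and takes C2 from a closed-shell asymmetric catalysis.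

Key step: step 15

Assumption: the (Sa,Sc,Sc) antipode of the phosphoramidite ligand is taken to give the (S)-ether 23 (recalled sense of induction for aryl-substituted allyl carbonates, not verified); if a trial with 2-iodo-3-methoxyphenol points the other way, the (Ra,Rc,Rc) antipode is used and nothing else changes.

## Route

Step 1
Reactants: 1 (S)-epichlorohydrin; 2 diethyl malonate
Product: 3 ethyl (1R,5S)-2-oxo-3-oxabicyclo[3.1.0]hexane-1-carboxylate
Conditions: NaOEt, EtOH, reflux
Reagents that add atoms: none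
Why: Known epoxide-opening/3-exo-tet alkylation/lactonisation cascade: malonate opens the epoxide at CH2, the alkoxide closes a new epoxide with loss of chloride, and the second alkylation at the CH carbon goes with inversion, so (S)-1 gives the (1R,5S) lactone whose C5 becomes THF C4.

Step 2
Reactants: 4 3-bromo-5-methoxyphenol
Product: 5 3-bromo-5-methoxyphenyl N,N-diethylcarbamate
Conditions: ClC(O)NEt2, K2CO3, MeCN, reflux
Reagents that add atoms: diethylcarbamoyl chloride, CCN(CC)C(Cl)=O
Why: O-carbamoylation of the phenol; the carbamate later directs the metalation, makes ring B less nucleophilic than an alkyl ether would in the cationic closure of step 7, and is removed without acid.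

Step 3
Reactants: 5 3-bromo-5-methoxyphenyl N,N-diethylcarbamate; 3 ethyl (1R,5S)-2-oxo-3-oxabicyclo[3.1.0]hexane-1-carboxylate
Product: 7 ethyl (3R,4S)-4-{[3-(diethylcarbamoyloxy)-5-methoxyphenyl]methyl}-2-oxotetrahydrofuran-3-carboxylate, via arylmagnesium bromide 6 (not isolated)
Conditions: Mg, LiCl, THF, 25 °C; then CuI (10 mol %), 3, −30 → 0 °C
Reagents that add atoms: none
Why: LiCl-assisted magnesium insertion tolerates a hindered N,N-dialkylcarbamate, and copper-catalysed homoconjugate addition opens the doubly activated cyclopropane at its CH2 carbon, leaving the CH stereocentre (lactone C4, S) untouched; C3 is a malonate-type centre and is lost in step 4.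

Step 4
Reactants: 7 ethyl (3R,4S)-4-{[3-(diethylcarbamoyloxy)-5-methoxyphenyl]methyl}-2-oxotetrahydrofuran-3-carboxylate
Product: 8 3-methoxy-5-{[(3S)-5-oxotetrahydrofuran-3-yl]methyl}phenyl N,N-diethylcarbamate
Conditions: LiCl, H2O, DMSO, 140 °C
Reagents that add atoms: none
Why: Krapcho dealkoxycarbonylation under neutral conditions; carbamate and lactone survive and C4 is not enolisable.

Step 5
Reactants: 8 3-methoxy-5-{[(3S)-5-oxotetrahydrofuran-3-yl]methyl}phenyl N,N-diethylcarbamate; 9 3-(benzyloxy)-4-methoxybenzaldehyde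
Product: 11 3-{[(3S,4R)-4-{[3-(benzyloxy)-4-methoxyphenyl](hydroxy)methyl}-5-oxotetrahydrofuran-3-yl]methyl}-5-methoxyphenyl N,N-diethylcarbamate (trans lactone, both carbinol epimers), via lithium enolate 10 (not isolated)
Conditions: LiN(SiMe3)2, THF, −78 °C; then 9, −78 °C
Reagents that add atoms: none
Why: Aldol addition of the lactone lithium enolate; the aldehyde enters anti to the C4 benzyl group, which fixes the trans lactone (the later 3,4-cis THF), while the carbinol centre forms as a mixture that step 7 erases.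

Step 6
Reactants: 11 3-{[(3S,4R)-4-{[3-(benzyloxy)-4-methoxyphenyl](hydroxy)methyl}-5-oxotetrahydrofuran-3-yl]methyl}-5-methoxyphenyl N,N-diethylcarbamate
Product: 12 3-[(2S,3S)-3-{[3-(benzyloxy)-4-methoxyphenyl](hydroxy)methyl}-4-hydroxy-2-(hydroxymethyl)butyl]-5-methoxyphenyl N,N-diethylcarbamate (carbinol epimers)
Conditions: LiBH4, MeOH (1 equiv), THF, 0 °C → rt
Reagents that add atoms: none
Why: LiBH4 reduces the lactone to the 1,4-diol and leaves the aryl carbamate alone, which LiAlH4 would not.

Step 7
Reactants: 12 3-[(2S,3S)-3-{[3-(benzyloxy)-4-methoxyphenyl](hydroxy)methyl}-4-hydroxy-2-(hydroxymethyl)butyl]-5-methoxyphenyl N,N-diethylcarbamate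
Product: 13 3-{[(3S,4S,5R)-5-[3-(benzyloxy)-4-methoxyphenyl]-4-(hydroxymethyl)tetrahydrofuran-3-yl]methyl}-5-methoxyphenyl N,N-diethylcarbamate
Conditions: camphorsulfonic acid (10 mol %), CH2Cl2, 0 °C
Reagents that add atoms: none
Why: Acid-catalysed SN1 cycloetherification as used for lariciresinol-type lignans: both carbinol epimers give the same p-methoxy-stabilised benzylic cation, which is captured 5-exo by the hydroxymethyl group on the benzyl-bearing carbon (the other could only form an oxetane), the aryl group taking the face opposite both neighbours so that the aryl-bearing carbon becomes R (2,3-trans); with the carbamate in place ring B is no more nucleophilic than an ordinary lignan arene, so Friedel–Crafts closure to an aryltetralin should stay slow at this acidity.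

Step 8
Reactants: 13 3-{[(3S,4S,5R)-5-[3-(benzyloxy)-4-methoxyphenyl]-4-(hydroxymethyl)tetrahydrofuran-3-yl]methyl}-5-methoxyphenyl N,N-diethylcarbamate
Product: 14 3-{[(3S,4S,5R)-5-[3-(benzyloxy)-4-methoxyphenyl]-4-{[(tert-butyldimethylsilyl)oxy]methyl}tetrahydrofuran-3-yl]methyl}-5-methoxyphenyl N,N-diethylcarbamate
Conditions: TBSCl, imidazole, DMF, rt
Reagents that add atoms: tert-butyldimethylsilyl chloride, CC(C)(C)[Si](C)(C)Cl
Why: Standard silylation of the primary alcohol, needed for the organolithium step and kept until step 17.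

Step 9
Reactants: 14 3-{[(3S,4S,5R)-5-[3-(benzyloxy)-4-methoxyphenyl]-4-{[(tert-butyldimethylsilyl)oxy]methyl}tetrahydrofuran-3-yl]methyl}-5-methoxyphenyl N,N-diethylcarbamate
Product: 16 5-{[(3S,4S,5R)-5-[3-(benzyloxy)-4-methoxyphenyl]-4-{[(tert-butyldimethylsilyl)oxy]methyl}tetrahydrofuran-3-yl]methyl}-2-iodo-3-methoxyphenyl N,N-diethylcarbamate, via aryllithium 15 (not isolated)
Conditions: s-BuLi, TMEDA, THF, −78 °C; then I2, −78 °C → rt
Reagents that add atoms: iodine, II
Why: Directed ortho-metalation: carbamate and methoxy group cooperate at the one C–H between them (the future C3a), the aryllithium does not undergo anionic Fries rearrangement at −78 °C, and iodine quench gives the iodide.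

Step 10
Reactants: 16 5-{[(3S,4S,5R)-5-[3-(benzyloxy)-4-methoxyphenyl]-4-{[(tert-butyldimethylsilyl)oxy]methyl}tetrahydrofuran-3-yl]methyl}-2-iodo-3-methoxyphenyl N,N-diethylcarbamate
Product: 17 5-{[(3S,4S,5R)-5-[3-(benzyloxy)-4-methoxyphenyl]-4-{[(tert-butyldimethylsilyl)oxy]methyl}tetrahydrofuran-3-yl]methyl}-2-iodo-3-methoxyphenol
Conditions: Cp2Zr(H)Cl (3 equiv), THF, rt
Reagents that add atoms: none
Why: Known reductive cleavage of aryl O-carbamates by zirconocene chloride hydride (hydrozirconation of the C=O, collapse to the zirconium aryloxide and a formamide); the substrate has no other carbonyl and no alkene, and aryl iodide, silyl ether and benzylic ethers are inert, so the phenol is freed without acid.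

Step 11
Reactants: 18 4-(benzyloxy)-3-methoxybenzaldehyde
Product: 19 ethyl (E)-3-[4-(benzyloxy)-3-methoxyphenyl]prop-2-enoate
Conditions: (EtO)2P(O)CH2CO2Et, NaH, THF, 0 °C → rt
Reagents that add atoms: triethyl phosphonoacetate, CCOC(=O)CP(=O)(OCC)OCC
Why: Horner–Wadsworth–Emmons olefination gives the (E)-cinnamate.

Step 12
Reactants: 19 ethyl (E)-3-[4-(benzyloxy)-3-methoxyphenyl]prop-2-enoate
Product: 20 (E)-3-[4-(benzyloxy)-3-methoxyphenyl]prop-2-en-1-ol
Conditions: i-Bu2AlH, CH2Cl2, −78 °C
Reagents that add atoms: none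
Why: 1,2-Reduction of the unsaturated ester to the allylic alcohol at low temperature.

Step 13
Reactants: 20 (E)-3-[4-(benzyloxy)-3-methoxyphenyl]prop-2-en-1-ol
Product: 21 (E)-3-[4-(benzyloxy)-3-methoxyphenyl]prop-2-en-1-yl methyl carbonate
Conditions: ClCO2Me, pyridine, CH2Cl2, 0 °C
Reagents that add atoms: methyl chloroformate, COC(Cl)=O
Why: Carbonate formation under buffered conditions, which avoid ionisation of the electron-rich cinnamyl alcohol.

Step 14
Reactants: 17 5-{[(3S,4S,5R)-5-[3-(benzyloxy)-4-methoxyphenyl]-4-{[(tert-butyldimethylsilyl)oxy]methyl}tetrahydrofuran-3-yl]methyl}-2-iodo-3-methoxyphenol; 21 (E)-3-[4-(benzyloxy)-3-methoxyphenyl]prop-2-en-1-yl methyl carbonate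
Product: 23 tert-butyl{[(2R,3S,4S)-2-[3-(benzyloxy)-4-methoxyphenyl]-4-{[3-{[(1S)-1-[4-(benzyloxy)-3-methoxyphenyl]prop-2-en-1-yl]oxy}-4-iodo-5-methoxyphenyl]methyl}tetrahydrofuran-3-yl]methoxy}dimethylsilane, via lithium aryloxide 22 (not isolated)
Conditions: LiN(SiMe3)2, THF, 0 °C; then 21, [Ir(cod)Cl]2 (2 mol %), (Sa,Sc,Sc)-O,O′-(1,1′-binaphthyl-2,2′-diyl) N,N-bis(1-phenylethyl)phosphoramidite (4 mol %), THF, 35 °C
Reagents that add atoms: none
Why: Iridium-catalysed asymmetric allylic etherification: the cyclometalated iridium–phosphoramidite complex ionises the linear carbonate and the aryloxide attacks the aryl-substituted allyl terminus (branched product) on the face fixed by the ligand, which sets DHB C2 as S independently of the remote THF centres; moderate temperature and quenching at full conversion limit re-ionisation of the product.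

Step 15
Reactants: 23 tert-butyl{[(2R,3S,4S)-2-[3-(benzyloxy)-4-methoxyphenyl]-4-{[3-{[(1S)-1-[4-(benzyloxy)-3-methoxyphenyl]prop-2-en-1-yl]oxy}-4-iodo-5-methoxyphenyl]methyl}tetrahydrofuran-3-yl]methoxy}dimethylsilane
Product: 25 (2S,3S)-2-[4-(benzyloxy)-3-methoxyphenyl]-6-{[(3S,4S,5R)-5-[3-(benzyloxy)-4-methoxyphenyl]-4-{[(tert-butyldimethylsilyl)oxy]methyl}tetrahydrofuran-3-yl]methyl}-4-methoxy-3-[(4,4,5,5-tetramethyl-1,3,2-dioxaborolan-2-yl)methyl]-2,3-dihydro-1-benzofuran (2,3-trans), via catechol boronate 24 (not isolated)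
Conditions: B2cat2 (3 equiv), DMA, blue LEDs (450 nm), 25 °C; then pinacol, Et3N, 25 °C
Reagents that add atoms: bis(catecholato)diboron, B1(Oc2ccccc2O1)B1Oc2ccccc2O1; pinacol, CC(C)(O)C(C)(C)O
Why: Proposed new method: visible light starts a chain in which the DMA-ligated boryl radical from B2cat2 takes the iodine atom of 23 to give the σ-aryl radical at C3a, this radical adds to the internal vinyl carbon in a 5-exo-trig closure (the dihydrofuran ring, C3a–C3 bond) far faster than it can be borylated bimolecularly, and the primary radical on the exocyclic carbon is captured by B2cat2·DMA to give 24 and a new boryl radical. The closest known reaction types are the light-driven radical borylation of alkyl and aryl iodides with B2cat2 in amide solvents and the tin-hydride 5-exo cyclisation of ortho-halophenyl 1-arylallyl ethers to trans-2-aryl-3-methyl-dihydrobenzofurans; joining the two on this substrate class is the extension. The new C3 centre is set by C2: in the chair-like 5-exo transition state the C2 aryl group sits pseudo-equatorial, so the CH2 group ends trans to it (2S,3S in 24 and 25, the descriptor at C3 differing from that of the alcohol only because boron ranks below carbon). The step needs cyclisation before borylation (secured by the unimolecular rate of an ortho-allyloxyaryl radical), 5-exo before 6-endo (secured by the unsubstituted alkene terminus) and an intact allylic ether (neutral medium at room temperature). Pinacol and Et3N then exchange the labile catechol ester for the pinacol ester 25, which can be chromatographed.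

Step 16
Reactants: 25 (2S,3S)-2-[4-(benzyloxy)-3-methoxyphenyl]-6-{[(3S,4S,5R)-5-[3-(benzyloxy)-4-methoxyphenyl]-4-{[(tert-butyldimethylsilyl)oxy]methyl}tetrahydrofuran-3-yl]methyl}-4-methoxy-3-[(4,4,5,5-tetramethyl-1,3,2-dioxaborolan-2-yl)methyl]-2,3-dihydro-1-benzofuran
Product: 26 [(2S,3R)-2-[4-(benzyloxy)-3-methoxyphenyl]-6-{[(3S,4S,5R)-5-[3-(benzyloxy)-4-methoxyphenyl]-4-{[(tert-butyldimethylsilyl)oxy]methyl}tetrahydrofuran-3-yl]methyl}-4-methoxy-2,3-dihydro-1-benzofuran-3-yl]methanol
Conditions: NaBO3·4H2O, THF/H2O (1:1), rt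
Reagents that add atoms: sodium perborate, [Na+].[O-]OB=O
Why: Oxidation of the primary alkylboronate with perborate (boron-to-oxygen 1,2-shift); silyl and benzyl ethers and both cyclic benzylic ethers tolerate the mildly basic medium, and no stereocentre is touched.

Step 17
Reactants: 26 [(2S,3R)-2-[4-(benzyloxy)-3-methoxyphenyl]-6-{[(3S,4S,5R)-5-[3-(benzyloxy)-4-methoxyphenyl]-4-{[(tert-butyldimethylsilyl)oxy]methyl}tetrahydrofuran-3-yl]methyl}-4-methoxy-2,3-dihydro-1-benzofuran-3-yl]methanol
Product: 27 [(2S,3R)-2-[4-(benzyloxy)-3-methoxyphenyl]-6-{[(3S,4S,5R)-5-[3-(benzyloxy)-4-methoxyphenyl]-4-(hydroxymethyl)tetrahydrofuran-3-yl]methyl}-4-methoxy-2,3-dihydro-1-benzofuran-3-yl]methanol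
Conditions: Bu4NF, THF, 0 °C → rt
Reagents that add atoms: none
Why: Fluoride-induced desilylation; both phenols are still benzylated, so no phenoxide can open the DHB through a quinone methide.

Step 18
Reactants: 27 [(2S,3R)-2-[4-(benzyloxy)-3-methoxyphenyl]-6-{[(3S,4S,5R)-5-[3-(benzyloxy)-4-methoxyphenyl]-4-(hydroxymethyl)tetrahydrofuran-3-yl]methyl}-4-methoxy-2,3-dihydro-1-benzofuran-3-yl]methanol
Product: 28 5-[(2R,3S,4S)-4-{[(2S,3R)-2-(4-hydroxy-3-methoxyphenyl)-3-(hydroxymethyl)-4-methoxy-2,3-dihydro-1-benzofuran-6-yl]methyl}-3-(hydroxymethyl)tetrahydrofuran-2-yl]-2-methoxyphenol (CNP0242386.1)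
Conditions: H2 (1 atm), Pd/C (10 %), EtOAc, rt
Reagents that add atoms: none
Why: Hydrogenolysis of the two aryl benzyl ethers, which cleave much faster than the cyclic benzylic C–O bonds of the DHB and THF under 1 atm H2 in a neutral aprotic solvent; the reaction is stopped after uptake of two equivalents.

## Compound list

1 | (S)-epichlorohydrin | ClC[C@@H]1CO1 | starting material
2 | diethyl malonate | CCOC(=O)CC(=O)OCC | starting material
3 | ethyl (1R,5S)-2-oxo-3-oxabicyclo[3.1.0]hexane-1-carboxylate | CCOC(=O)[C@@]12C[C@@H]1COC2=O | intermediate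
4 | 3-bromo-5-methoxyphenol | COc1cc(O)cc(Br)c1 | starting material
5 | 3-bromo-5-methoxyphenyl N,N-diethylcarbamate | CCN(CC)C(=O)Oc1cc(OC)cc(Br)c1 | intermediate
6 | [3-(diethylcarbamoyloxy)-5-methoxyphenyl]magnesium bromide (formed in situ) | CCN(CC)C(=O)Oc1cc(OC)cc([Mg]Br)c1 | intermediate
7 | ethyl (3R,4S)-4-{[3-(diethylcarbamoyloxy)-5-methoxyphenyl]methyl}-2-oxotetrahydrofuran-3-carboxylate | O=C1OC[C@@H](Cc2cc(OC)cc(OC(=O)N(CC)CC)c2)[C@@H]1C(=O)OCC | intermediate
8 | 3-methoxy-5-{[(3S)-5-oxotetrahydrofuran-3-yl]methyl}phenyl N,N-diethylcarbamate | O=C1OC[C@@H](Cc2cc(OC)cc(OC(=O)N(CC)CC)c2)C1 | intermediate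
9 | 3-(benzyloxy)-4-methoxybenzaldehyde | COc1ccc(C=O)cc1OCc1ccccc1 | starting material
10 | lithium (4S)-4-{[3-(diethylcarbamoyloxy)-5-methoxyphenyl]methyl}-4,5-dihydrofuran-2-olate (enolate of 8, formed in situ) | [Li]OC1=C[C@H](Cc2cc(OC)cc(OC(=O)N(CC)CC)c2)CO1 | intermediate
11 | 3-{[(3S,4R)-4-{[3-(benzyloxy)-4-methoxyphenyl](hydroxy)methyl}-5-oxotetrahydrofuran-3-yl]methyl}-5-methoxyphenyl N,N-diethylcarbamate (carbinol epimers) | O=C1OC[C@@H](Cc2cc(OC)cc(OC(=O)N(CC)CC)c2)[C@@H]1C(O)c1ccc(OC)c(OCc2ccccc2)c1 | intermediate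
12 | 3-[(2S,3S)-3-{[3-(benzyloxy)-4-methoxyphenyl](hydroxy)methyl}-4-hydroxy-2-(hydroxymethyl)butyl]-5-methoxyphenyl N,N-diethylcarbamate (carbinol epimers) | OC[C@@H](Cc1cc(OC)cc(OC(=O)N(CC)CC)c1)[C@@H](CO)C(O)c1ccc(OC)c(OCc2ccccc2)c1 | intermediate
13 | 3-{[(3S,4S,5R)-5-[3-(benzyloxy)-4-methoxyphenyl]-4-(hydroxymethyl)tetrahydrofuran-3-yl]methyl}-5-methoxyphenyl N,N-diethylcarbamate | COc1ccc([C@@H]2OC[C@@H](Cc3cc(OC)cc(OC(=O)N(CC)CC)c3)[C@H]2CO)cc1OCc1ccccc1 | intermediate
14 | 3-{[(3S,4S,5R)-5-[3-(benzyloxy)-4-methoxyphenyl]-4-{[(tert-butyldimethylsilyl)oxy]methyl}tetrahydrofuran-3-yl]methyl}-5-methoxyphenyl N,N-diethylcarbamate | COc1ccc([C@@H]2OC[C@@H](Cc3cc(OC)cc(OC(=O)N(CC)CC)c3)[C@H]2CO[Si](C)(C)C(C)(C)C)cc1OCc1ccccc1 | intermediate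
15 | 2-lithio derivative of 14, lithium on the ring carbon between OMe and carbamate (formed in situ) | COc1ccc([C@@H]2OC[C@@H](Cc3cc(OC)c([Li])c(OC(=O)N(CC)CC)c3)[C@H]2CO[Si](C)(C)C(C)(C)C)cc1OCc1ccccc1 | intermediate
16 | 5-{[(3S,4S,5R)-5-[3-(benzyloxy)-4-methoxyphenyl]-4-{[(tert-butyldimethylsilyl)oxy]methyl}tetrahydrofuran-3-yl]methyl}-2-iodo-3-methoxyphenyl N,N-diethylcarbamate | COc1ccc([C@@H]2OC[C@@H](Cc3cc(OC)c(I)c(OC(=O)N(CC)CC)c3)[C@H]2CO[Si](C)(C)C(C)(C)C)cc1OCc1ccccc1 | intermediate
17 | 5-{[(3S,4S,5R)-5-[3-(benzyloxy)-4-methoxyphenyl]-4-{[(tert-butyldimethylsilyl)oxy]methyl}tetrahydrofuran-3-yl]methyl}-2-iodo-3-methoxyphenol | COc1ccc([C@@H]2OC[C@@H](Cc3cc(OC)c(I)c(O)c3)[C@H]2CO[Si](C)(C)C(C)(C)C)cc1OCc1ccccc1 | intermediate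
18 | 4-(benzyloxy)-3-methoxybenzaldehyde | COc1cc(C=O)ccc1OCc1ccccc1 | starting material
19 | ethyl (E)-3-[4-(benzyloxy)-3-methoxyphenyl]prop-2-enoate | CCOC(=O)/C=C/c1ccc(OCc2ccccc2)c(OC)c1 | intermediate
20 | (E)-3-[4-(benzyloxy)-3-methoxyphenyl]prop-2-en-1-ol | OC/C=C/c1ccc(OCc2ccccc2)c(OC)c1 | intermediate
21 | (E)-3-[4-(benzyloxy)-3-methoxyphenyl]prop-2-en-1-yl methyl carbonate | COC(=O)OC/C=C/c1ccc(OCc2ccccc2)c(OC)c1 | intermediate
22 | lithium phenolate of 17 (formed in situ) | COc1ccc([C@@H]2OC[C@@H](Cc3cc(OC)c(I)c(O[Li])c3)[C@H]2CO[Si](C)(C)C(C)(C)C)cc1OCc1ccccc1 | intermediate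
23 | tert-butyl{[(2R,3S,4S)-2-[3-(benzyloxy)-4-methoxyphenyl]-4-{[3-{[(1S)-1-[4-(benzyloxy)-3-methoxyphenyl]prop-2-en-1-yl]oxy}-4-iodo-5-methoxyphenyl]methyl}tetrahydrofuran-3-yl]methoxy}dimethylsilane | COc1ccc([C@@H]2OC[C@@H](Cc3cc(OC)c(I)c(O[C@H](c4ccc(OCc5ccccc5)c(OC)c4)C=C)c3)[C@H]2CO[Si](C)(C)C(C)(C)C)cc1OCc1ccccc1 | intermediate
24 | (2S,3S)-3-[(1,3,2-benzodioxaborol-2-yl)methyl] analogue of 25 (formed in situ) | COc1ccc([C@@H]2OC[C@@H](Cc3cc(OC)c4c(c3)O[C@H](c3ccc(OCc5ccccc5)c(OC)c3)[C@H]4CB3Oc5ccccc5O3)[C@H]2CO[Si](C)(C)C(C)(C)C)cc1OCc1ccccc1 | intermediate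
25 | (2S,3S)-2-[4-(benzyloxy)-3-methoxyphenyl]-6-{[(3S,4S,5R)-5-[3-(benzyloxy)-4-methoxyphenyl]-4-{[(tert-butyldimethylsilyl)oxy]methyl}tetrahydrofuran-3-yl]methyl}-4-methoxy-3-[(4,4,5,5-tetramethyl-1,3,2-dioxaborolan-2-yl)methyl]-2,3-dihydro-1-benzofuran | COc1ccc([C@@H]2OC[C@@H](Cc3cc(OC)c4c(c3)O[C@H](c3ccc(OCc5ccccc5)c(OC)c3)[C@H]4CB3OC(C)(C)C(C)(C)O3)[C@H]2CO[Si](C)(C)C(C)(C)C)cc1OCc1ccccc1 | intermediate
26 | [(2S,3R)-2-[4-(benzyloxy)-3-methoxyphenyl]-6-{[(3S,4S,5R)-5-[3-(benzyloxy)-4-methoxyphenyl]-4-{[(tert-butyldimethylsilyl)oxy]methyl}tetrahydrofuran-3-yl]methyl}-4-methoxy-2,3-dihydro-1-benzofuran-3-yl]methanol | COc1ccc([C@@H]2OC[C@@H](Cc3cc(OC)c4c(c3)O[C@H](c3ccc(OCc5ccccc5)c(OC)c3)[C@H]4CO)[C@H]2CO[Si](C)(C)C(C)(C)C)cc1OCc1ccccc1 | intermediate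
27 | [(2S,3R)-2-[4-(benzyloxy)-3-methoxyphenyl]-6-{[(3S,4S,5R)-5-[3-(benzyloxy)-4-methoxyphenyl]-4-(hydroxymethyl)tetrahydrofuran-3-yl]methyl}-4-methoxy-2,3-dihydro-1-benzofuran-3-yl]methanol | COc1ccc([C@@H]2OC[C@@H](Cc3cc(OC)c4c(c3)O[C@H](c3ccc(OCc5ccccc5)c(OC)c3)[C@H]4CO)[C@H]2CO)cc1OCc1ccccc1 | intermediate
28 | 5-[(2R,3S,4S)-4-{[(2S,3R)-2-(4-hydroxy-3-methoxyphenyl)-3-(hydroxymethyl)-4-methoxy-2,3-dihydro-1-benzofuran-6-yl]methyl}-3-(hydroxymethyl)tetrahydrofuran-2-yl]-2-methoxyphenol (CNP0242386.1) | COc1ccc([C@@H]2OC[C@@H](Cc3cc(OC)c4c(c3)O[C@H](c3ccc(O)c(OC)c3)[C@H]4CO)[C@H]2CO)cc1O | target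

## Step count and least certain steps

Total: 18 steps. Longest linear sequence: 14 steps (4 → 28 through steps 2–10 and 14–18; the same count from 1).

**Step 15 (key step, proposed new method).** Chain initiation and iodine-atom transfer may be sluggish for an electron-rich, doubly ortho-substituted aryl iodide. Boryl radicals may add to the terminal alkene before the aryl radical is formed. The 5-exo transition state may discriminate only moderately between trans and cis closure. Fallback with known chemistry: from 23, Bu3SnH and TEMPO in benzene at 60 °C effect the same 5-exo aryl radical cyclisation with nitroxide trapping of the primary radical. This gives (2S,3R)-2-[4-(benzyloxy)-3-methoxyphenyl]-4-methoxy-3-{[(2,2,6,6-tetramethylpiperidin-1-yl)oxy]methyl}-2,3-dihydro-1-benzofuran carrying the silylated THF unit at C6, F1. Zinc dust in AcOH/THF/H2O then cleaves the N–O bond and delivers alcohol 26, where the route continues with step 17.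

**Step 14.** The iridium catalyst may re-ionise the electron-rich branched ether, with loss of enantiomeric purity and drift to the linear ether. Capture of the allyl complex by the hindered, weakly nucleophilic ortho-iodo aryloxide may be slow. Fallback: from 18, vinylmagnesium bromide gives racemic 1-[4-(benzyloxy)-3-methoxyphenyl]prop-2-en-1-ol F2. Candida antarctica lipase B with vinyl acetate acylates the (R)-enantiomer, removed as (R)-1-[4-(benzyloxy)-3-methoxyphenyl]prop-2-en-1-yl acetate F3, and leaves (S)-1-[4-(benzyloxy)-3-methoxyphenyl]prop-2-en-1-ol F4. n-BuLi and Boc2O convert it into tert-butyl (S)-1-[4-(benzyloxy)-3-methoxyphenyl]prop-2-en-1-yl carbonate F5. [Cp*Ru(MeCN)3]PF6 (5 mol %) with phenol 17 in THF then gives the branched ether with overall retention, which is 23.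

**Step 3.** During the slow metal insertion the arylmagnesium species may take the carbamoyl group from a second molecule, and 1,2-addition to the lactone carbonyl may compete with ring opening. Fallback: from 4, MOMCl/i-Pr2NEt gives 1-bromo-3-methoxy-5-(methoxymethoxy)benzene F6. Its Grignard reagent (Mg, THF) opens 3 under CuI catalysis to ethyl (3R,4S)-4-{[3-methoxy-5-(methoxymethoxy)phenyl]methyl}-2-oxotetrahydrofuran-3-carboxylate F7. LiCl in wet DMSO at 140 °C gives (4S)-4-{[3-methoxy-5-(methoxymethoxy)phenyl]methyl}dihydrofuran-2(3H)-one F8, and HCl in MeOH frees (4S)-4-[(3-hydroxy-5-methoxyphenyl)methyl]dihydrofuran-2(3H)-one F9. ClC(O)NEt2/K2CO3 then gives 8.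

## Further compounds

F1 | step 15 | tert-butyl{[(2R,3S,4S)-2-[3-(benzyloxy)-4-methoxyphenyl]-4-{[(2S,3R)-2-[4-(benzyloxy)-3-methoxyphenyl]-4-methoxy-3-{[(2,2,6,6-tetramethylpiperidin-1-yl)oxy]methyl}-2,3-dihydro-1-benzofuran-6-yl]methyl}tetrahydrofuran-3-yl]methoxy}dimethylsilane | COc1ccc([C@@H]2OC[C@@H](Cc3cc(OC)c4c(c3)O[C@H](c3ccc(OCc5ccccc5)c(OC)c3)[C@H]4CON3C(C)(C)CCCC3(C)C)[C@H]2CO[Si](C)(C)C(C)(C)C)cc1OCc1ccccc1
F2 | step 14 | racemic 1-[4-(benzyloxy)-3-methoxyphenyl]prop-2-en-1-ol | C=CC(O)c1ccc(OCc2ccccc2)c(OC)c1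
F3 | step 14 | (R)-1-[4-(benzyloxy)-3-methoxyphenyl]prop-2-en-1-yl acetate | C=C[C@@H](OC(C)=O)c1ccc(OCc2ccccc2)c(OC)c1
F4 | step 14 | (S)-1-[4-(benzyloxy)-3-methoxyphenyl]prop-2-en-1-ol | C=C[C@H](O)c1ccc(OCc2ccccc2)c(OC)c1
F5 | step 14 | tert-butyl (S)-1-[4-(benzyloxy)-3-methoxyphenyl]prop-2-en-1-yl carbonate | C=C[C@H](OC(=O)OC(C)(C)C)c1ccc(OCc2ccccc2)c(OC)c1
F6 | step 3 | 1-bromo-3-methoxy-5-(methoxymethoxy)benzene | COCOc1cc(OC)cc(Br)c1
F7 | step 3 | ethyl (3R,4S)-4-{[3-methoxy-5-(methoxymethoxy)phenyl]methyl}-2-oxotetrahydrofuran-3-carboxylate | O=C1OC[C@@H](Cc2cc(OC)cc(OCOC)c2)[C@@H]1C(=O)OCC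
F8 | step 3 | (4S)-4-{[3-methoxy-5-(methoxymethoxy)phenyl]methyl}dihydrofuran-2(3H)-one | O=C1OC[C@@H](Cc2cc(OC)cc(OCOC)c2)C1
F9 | step 3 | (4S)-4-[(3-hydroxy-5-methoxyphenyl)methyl]dihydrofuran-2(3H)-one | O=C1OC[C@@H](Cc2cc(O)cc(OC)c2)C1
A1 | alternative 1 | methyl 2-[2-{[4-(benzyloxy)-3-methoxyphenyl]methoxy}-4-bromo-6-methoxyphenyl]-2-diazoacetate | COC(=O)C(=[N+]=[N-])c1c(OC)cc(Br)cc1OCc1ccc(OCc2ccccc2)c(OC)c1
A2 | alternative 1 | methyl (2S,3S)-2-[4-(benzyloxy)-3-methoxyphenyl]-6-bromo-4-methoxy-2,3-dihydro-1-benzofuran-3-carboxylate (trans) | Brc1cc(OC)c2c(c1)O[C@H](c1ccc(OCc3ccccc3)c(OC)c1)[C@H]2C(=O)OC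
A3 | alternative 2 | 3-{[(3S,4S,5R)-5-[3-(benzyloxy)-4-methoxyphenyl]-4-{[(tert-butyldimethylsilyl)oxy]methyl}tetrahydrofuran-3-yl]methyl}cyclobut-2-en-1-one | COc1ccc([C@@H]2OC[C@@H](CC3=CC(=O)C3)[C@H]2CO[Si](C)(C)C(C)(C)C)cc1OCc1ccccc1
A4 | alternative 2 | triisopropylsilyl ynol ether carrying the open-chain DHB C3/C2 unit (CH2OTBS and benzylic OTES) | CC(C)[Si](OC#C[C@H](CO[Si](C)(C)C(C)(C)C)[C@@H](O[Si](CC)(CC)CC)c1ccc(OCc2ccccc2)c(OC)c1)(C(C)C)C(C)C
A5 | alternative 2 | ring-B resorcinol mono-TIPS ether carrying both halves | COc1ccc([C@@H]2OC[C@@H](Cc3cc(O[Si](C(C)C)(C(C)C)C(C)C)c([C@H](CO[Si](C)(C)C(C)(C)C)[C@@H](O[Si](CC)(CC)CC)c4ccc(OCc5ccccc5)c(OC)c4)c(O)c3)[C@H]2CO[Si](C)(C)C(C)(C)C)cc1OCc1ccccc1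
A6 | alternative 3 | 5-substituted cyclohexane-1,3-dione carrying the acetylated THF unit | COc1ccc([C@@H]2OC[C@@H](CC3CC(=O)CC(=O)C3)[C@H]2COC(C)=O)cc1OCc1ccccc1
A7 | alternative 3 | N-[(E)-3-(4-benzyloxy-3-methoxyphenyl)prop-2-enoyl]camphorsultam | COc1cc(/C=C/C(=O)N2[C@H]3C[C@@H]4CC[C@@]3(CS2(=O)=O)C4(C)C)ccc1OCc1ccccc1
A8 | alternative 3 | trans-2-aryl-3-(sultam carbonyl)-4-oxo-2,3,4,5,6,7-hexahydrobenzofuran (mixture at C6) | COc1ccc([C@@H]2OC[C@@H](CC3CC(=O)C4=C(C3)O[C@H](c3ccc(OCc5ccccc5)c(OC)c3)[C@H]4C(=O)N3[C@H]4C[C@@H]5CC[C@@]4(CS3(=O)=O)C5(C)C)[C@H]2COC(C)=O)cc1OCc1ccccc1
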